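**Plan**

1. Retrosynthetic cuts: the O1 isovalerate and the O7 p-coumarate come off first and C11 goes back to a carbonyl group. The bicycle is then opened at C5–C9 and O2–C1 (retro hetero-Diels–Alder) and at C4=C5 (retro-Knoevenagel). The chain is finally cut at C8–C9.
2. Enabling feature: C1 (acetal) and C3 (enol ether) are two aldehyde-level carbons in a 1,5-relationship along C1–C9–C5–C4–C3. O2=C3–C4=C5 of the dihydropyran ring is therefore a 1-oxadiene, C9=C1 an enol ether, and the C6–C7–C8 edge of the cyclopentane ring the tether between them.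
3. Forward: 2-deoxy-D-ribose is converted into an acyclic C5 aldehyde carrying an (E)-2-ethoxyvinyl group on C8 (steps 1–10). Condensation with methyl formylacetate and in-flask cycloaddition then close the cyclopentane and the dihydropyran together (step 12).
4. End game (steps 13–21): C11 ester to aldehyde, C1 acetal to lactol to isovalerate, O7 unmasked and coumaroylated, silyl groups removed, C11 aldehyde reduced last. In this order iBu2AlH never meets a lactol or an acyl group, and aqueous acid never meets an electron-rich enol ether.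
5. Stereochemistry: C7 is C3 of the sugar. C8 comes from chelation-controlled alkynylation of the C8 ketone. C5 and C9 come from the cis-selective cycloaddition on the face away from O7 and C10. C1 comes from the (E)-enol ether in the cycloaddition and, after hydrolysis, from β-selective acylation of the lactol.

Key step: step 12

Remark: iridoid numbering is used for all compounds (C1 acetal carbon, O2, C3=C4, C5 and C9 ring fusion, C6, C7, C8, C10 on C8, C11 on C4; β is the face of H5 and H9); ethoxyacetylene is taken as its commercial solution in hexanes, and lactol 20 is drawn as its 1β anomer.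

**Route**

Step 1
Reactants: 1 2-deoxy-D-ribose
Product: 2 2-deoxy-D-erythro-pentose diethyl dithioacetal
Conditions: EtSH, conc. HCl, 0 °C
Reagents that add atoms: ethanethiol, CCS
Why: Acid-catalysed dithioacetalisation opens the 2-deoxy sugar to its acyclic form and masks the future C5 aldehyde in a form that survives base, hydride and organometallic reagents, with no stereocentre touched.

Step 2
Reactants: 2 2-deoxy-D-erythro-pentose diethyl dithioacetal
Product: 3 2-deoxy-4,5-O-isopropylidene-D-erythro-pentose diethyl dithioacetal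
Conditions: 2,2-dimethoxypropane, TsOH·H2O (cat.), acetone, 0 °C → rt
Reagents that add atoms: 2,2-dimethoxypropane, COC(C)(C)OC
Why: Acid-catalysed transacetalisation favours the terminal 1,3-dioxolane over the cis-disubstituted dioxolane of the erythro 3,4-diol and over the 1,3-dioxane, so only the 3-hydroxyl (future O7) stays free.

Step 3
Reactants: 3 2-deoxy-4,5-O-isopropylidene-D-erythro-pentose diethyl dithioacetal
Product: 4 2-deoxy-4,5-O-isopropylidene-3-O-(4-methoxybenzyl)-D-erythro-pentose diethyl dithioacetal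
Conditions: NaH, 4-methoxybenzyl chloride, Bu4NI (cat.), THF/DMF, 0 °C → rt
Reagents that add atoms: 4-methoxybenzyl chloride, COc1ccc(CCl)cc1
Why: Williamson etherification installs at O7 a chelating benzyl-type ether that is needed for step 7 and can later be removed oxidatively without acid or base.

Step 4
Reactants: 4 2-deoxy-4,5-O-isopropylidene-3-O-(4-methoxybenzyl)-D-erythro-pentose diethyl dithioacetal
Product: 5 2-deoxy-3-O-(4-methoxybenzyl)-D-erythro-pentose diethyl dithioacetal (4,5-diol)
Conditions: AcOH/H2O (4:1), 40 °C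
Reagents that add atoms: none
Why: Mild acid hydrolysis of the isopropylidene acetal frees the 4,5-diol while the dithioacetal and the benzyl-type ether are stable to aqueous acetic acid.

Step 5
Reactants: 5 2-deoxy-3-O-(4-methoxybenzyl)-D-erythro-pentose diethyl dithioacetal
Product: 6 5-O-[tert-butyl(diphenyl)silyl]-2-deoxy-3-O-(4-methoxybenzyl)-D-erythro-pentose diethyl dithioacetal
Conditions: tBuPh2SiCl, imidazole, CH2Cl2, 0 °C
Reagents that add atoms: tert-butyl(chloro)diphenylsilane, CC(C)(C)[Si](Cl)(c1ccccc1)c1ccccc1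
Why: Sterically controlled silylation takes the primary hydroxyl (future O10) only and gives a bulky, acid-stable, non-chelating ether next to the secondary hydroxyl that is to be oxidised.

Step 6
Reactants: 6 5-O-[tert-butyl(diphenyl)silyl]-2-deoxy-3-O-(4-methoxybenzyl)-D-erythro-pentose diethyl dithioacetal
Product: 7 (3S)-1-{[tert-butyl(diphenyl)silyl]oxy}-5,5-bis(ethylsulfanyl)-3-[(4-methoxybenzyl)oxy]pentan-2-one (C8 ketone)
Conditions: Dess–Martin periodinane, pyridine, CH2Cl2, 0 °C → rt
Reagents that add atoms: none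
Why: Dess–Martin oxidation of the secondary alcohol under buffered, anhydrous conditions gives the α-alkoxy ketone without epimerising C7 and without touching the dithioacetal.

Step 7
Reactants: 7 C8 ketone, 8 ethoxyacetylene
Product: 10 (3R,4S)-3-({[tert-butyl(diphenyl)silyl]oxy}methyl)-1-ethoxy-6,6-bis(ethylsulfanyl)-4-[(4-methoxybenzyl)oxy]hex-1-yn-3-ol, via ethoxyethynylmagnesium bromide 9 (not isolated)
Conditions: 8, EtMgBr, THF, 0 °C → rt; then 7, THF, −78 → −30 °C; aq. NH4Cl
Reagents that add atoms: none
Why: The alkynyl Grignard reagent 9 formed by deprotonation of 8 adds to the ketone through a five-membered magnesium chelate between the C8 carbonyl oxygen and the O7 ether (Cram-chelate addition, the bulky silyl ether at O10 does not compete), and attack anti to the C6 branch sets C8 as R with O8 syn to O7 in the zigzag chain.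

Step 8
Reactants: 10 propargylic alcohol
Product: 11 (1E,3R,4S)-3-({[tert-butyl(diphenyl)silyl]oxy}methyl)-1-ethoxy-6,6-bis(ethylsulfanyl)-4-[(4-methoxybenzyl)oxy]hex-1-en-3-ol
Conditions: LiAlH4, THF, 0 °C; aq. KNaC4H4O6 (potassium sodium tartrate)
Reagents that add atoms: none
Why: Hydroxyl-directed trans-hydroalumination of the alkynyl carbinol followed by protonolysis gives the (E)-enol ether, and the dithioacetal, ethers and silyl ether are inert to the hydride at 0 °C.

Step 9
Reactants: 11 (E)-enol ether carbinol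
Product: 12 triethylsilyl ether of 11 at O8
Conditions: Et3SiOTf, 2,6-lutidine, CH2Cl2, −78 °C
Reagents that add atoms: triethylsilyl trifluoromethanesulfonate, CC[Si](CC)(CC)OS(=O)(=O)C(F)(F)F
Why: Silyl triflate with a hindered base is the standard silylation of a tertiary alcohol, and the cap prevents later oxa-Michael addition of O8 to the alkylidene and ionisation of the γ-oxygenated enol ether while the lutidine keeps the medium non-acidic.

Step 10
Reactants: 12 triethylsilyl ether
Product: 13 (3S,4R,5E)-4-({[tert-butyl(diphenyl)silyl]oxy}methyl)-6-ethoxy-3-[(4-methoxybenzyl)oxy]-4-[(triethylsilyl)oxy]hex-5-enal (C5 aldehyde)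
Conditions: MeI, CaCO3, MeCN/H2O (9:1), 40 °C
Reagents that add atoms: water, O
Why: Alkylative dithioacetal hydrolysis (S-methylation, loss of EtSMe, capture of the thionium ion by water) runs at buffered neutral pH without a thiophilic metal or halonium source, conditions to which the enol ether and both silyl ethers should be inert.

Step 11
Reactants: 14 methyl 3,3-dimethoxypropanoate
Product: 15 methyl formylacetate (methyl 3-oxopropanoate)
Conditions: 1 M aq. HCl, 0 °C → rt; extraction into CH2Cl2, dried over Na2SO4, used at once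
Reagents that add atoms: water, O
Why: Acid-catalysed acetal hydrolysis liberates the β-formyl ester, which does not store and is therefore taken directly into the condensation.

Step 12
Reactants: 13 C5 aldehyde, 15 methyl formylacetate
Product: 17 methyl ester cycloadduct (1β-OEt, 5β-H, 9β-H, 7β-O-(4-methoxybenzyl), 8α-OSiEt3, 8β-CH2OSiPh2tBu, C11 = CO2Me), via alkylidene formylacetate 16 (not isolated)
Conditions: 15 (2 equiv), ethylenediammonium diacetate (20 mol%), Na2SO4, CH2Cl2, 0 °C → rt
Reagents that add atoms: none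
Why: The diammonium diacetate mediates Knoevenagel condensation of 13 with the 1,3-dicarbonyl compound 15 (iminium formation, C–C bond formation at C4, loss of water), and the resulting 2-formylacrylate 16, an electron-poor 1-oxadiene O2=C3–C4=C5, is intercepted by the tethered electron-rich enol ether C9=C1 in a concerted, asynchronous [4+2] cycloaddition of inverse electron demand in which the C5–C9 bond leads and the O2–C1 bond follows. The closest known reaction type is the domino Knoevenagel/intramolecular hetero-Diels–Alder reaction of aldehydes that carry a tethered enol ether. The cyclopentane closes through C5–C9 across the three-atom tether C6–C7–C8 (5-exo with respect to the enol ether), and the dihydropyran is the six-membered ring of the cycloaddition itself, completed by O2–C1. C5 and C9 become cis because a three-atom tether cannot span a trans-fused transition state; their absolute sense is set by C8 and C7, whose tBuPh2SiOCH2 and 4-methoxybenzyloxy groups take the convex face away from the forming pyran while the smaller Et3SiO group lies beneath it; C1 follows from suprafacial addition to the (E)-enol ether with the ethoxy group exo and trans to C8 (1β). The step needs the formyl rather than the ester carbonyl as the heteroatom terminus and needs C9, not C1, to bond to C5; the lower-lying, unhindered formyl group of the interconverting alkene isomers of 16 and the polarity match between nucleophilic C9 and electrophilic C5, reinforced by the tether length, should secure both.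

Step 13
Reactants: 17 methyl ester cycloadduct
Product: 18 C11 allylic alcohol (C11 = CH2OH, otherwise as 17)
Conditions: iBu2AlH, CH2Cl2, −78 → −20 °C; aq. KNaC4H4O6 (potassium sodium tartrate)
Reagents that add atoms: none
Why: iBu2AlH reduction of the β-alkoxyacrylate (vinylogous carbonate) ester gives the allylic alcohol while the acetal, the ethers and the silyl ethers are inert.

Step 14
Reactants: 18 C11 allylic alcohol
Product: 19 C11 aldehyde (C11 = CHO, 1β-OEt, otherwise as 17)
Conditions: MnO2, CH2Cl2, rt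
Reagents that add atoms: none
Why: MnO2 oxidation of the allylic alcohol gives the β-alkoxyacrolein, which restores the push–pull deactivation of the enol ether needed for the acid step and leaves C11 at a level that a borohydride can reduce at the very end in the presence of esters.

Step 15
Reactants: 19 C11 aldehyde
Product: 20 lactol (1β-OH, 8α-OH, 7β-O-(4-methoxybenzyl), 8β-CH2OSiPh2tBu, C11 = CHO)
Conditions: 1 M aq. HCl/THF (1:4), 0 °C → rt
Reagents that add atoms: water, O
Why: Acid-catalysed hydrolysis cleaves the mixed acetal (its ring oxygen is a vinylogous formate and leaves readily, while the push–pull enol ether itself resists acid) together with the acid-labile tertiary Et3Si ether, and the tBuPh2Si and 4-methoxybenzyl ethers survive dilute acid.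

Step 16
Reactants: 20 lactol
Product: 21 1β-O-isovaleryl lactol ester (8α-OH, 7β-O-(4-methoxybenzyl), 8β-CH2OSiPh2tBu, C11 = CHO)
Conditions: (iPrCH2CO)2O, pyridine, 4-(dimethylamino)pyridine (cat.), CH2Cl2, −20 → 0 °C
Reagents that add atoms: 3-methylbutanoic anhydride, CC(C)CC(=O)OC(=O)CC(C)C
Why: Acyl-transfer catalysed O-acylation takes the hemiacetal hydroxyl, the only one besides the unreactive tertiary C8–OH, and because the anomers interconvert by ring–chain tautomerism the 1β-oxygen, trans to the quaternary C8 on the convex face and anomerically stabilised, should be acylated, which sets C1 by substrate control.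

Step 17
Reactants: 21 1β-O-isovaleryl lactol ester
Product: 22 C7 alcohol (7β-OH, 8α-OH, 1β-O-isovaleryl, 8β-CH2OSiPh2tBu, C11 = CHO)
Conditions: 2,3-dichloro-5,6-dicyano-1,4-benzoquinone (DDQ), CH2Cl2/aq. NaH2PO4–Na2HPO4 buffer (pH 7), 0 °C
Reagents that add atoms: none
Why: Oxidative cleavage of the 4-methoxybenzyl ether by DDQ (benzylic oxocarbenium ion, then hydrolysis) spares the electron-poor enol ether, the anomeric ester and the silyl ether, and the trans relationship of O7 and O8 prevents anisylidene acetal formation.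

Step 18
Reactants: 23 p-coumaric acid
Product: 25 (E)-3-[4-(tert-butyldimethylsilyloxy)phenyl]acrylic acid, via bis-silylated coumarate 24 (not isolated)
Conditions: tBuMe2SiCl (2.2 equiv), imidazole, DMF, rt; then AcOH/THF/H2O, rt
Reagents that add atoms: tert-butyl(chloro)dimethylsilane, CC(C)(C)[Si](C)(C)Cl
Why: Silylation of both phenol and acid followed by selective solvolysis of the labile silyl ester leaves only the phenol masked, so the acid can be activated without self-acylation.

Step 19
Reactants: 22 C7 alcohol, 25 (E)-3-[4-(tert-butyldimethylsilyloxy)phenyl]acrylic acid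
Product: 26 protected 11-oxo-luzonoid A (1β-O-isovaleryl, 7β-O-(E)-4-silyloxycinnamoyl, 8α-OH, 8β-CH2OSiPh2tBu, C11 = CHO)
Conditions: N,N'-dicyclohexylcarbodiimide (DCC), 4-(dimethylamino)pyridine (0.3 equiv), CH2Cl2, 0 °C → rt
Reagents that add atoms: none
Why: Steglich esterification acylates the secondary C7 hydroxyl with retention at C7, while the tertiary C8 hydroxyl does not react and the neutral conditions leave the anomeric ester in place.

Step 20
Reactants: 26 protected 11-oxo-luzonoid A
Product: 27 11-oxo-luzonoid A (C11 = CHO, all hydroxyls free)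
Conditions: Bu4NF, AcOH (1:1), THF, 0 °C → rt
Reagents that add atoms: none
Why: Fluoride-mediated desilylation buffered with acetic acid removes the aryl and the primary alkyl silyl ether without the basicity that would drive coumaroyl migration from O7 to O10 or loss of the anomeric ester, and it is done while the enol ether is still deactivated by the formyl group.

Step 21
Reactants: 27 11-oxo-luzonoid A
Product: 28 luzonoid A
Conditions: NaBH4, CeCl3·7H2O, MeOH/THF, −78 → −40 °C
Reagents that add atoms: none
Why: Luche reduction adds hydride in 1,2-fashion to the vinylogous formyl group much faster than borohydride attacks the two esters or the cinnamate double bond, so the C11 hydroxymethyl group appears in a short, cold final step.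

**Compound list**

1 | 2-deoxy-D-ribose (2-deoxy-D-erythro-pentose) | O=CC[C@H](O)[C@H](O)CO | starting material
2 | 2-deoxy-D-erythro-pentose diethyl dithioacetal, (2R,3S)-5,5-bis(ethylsulfanyl)pentane-1,2,3-triol | CCSC(SCC)C[C@H](O)[C@H](O)CO | intermediate
3 | 2-deoxy-4,5-O-isopropylidene-D-erythro-pentose diethyl dithioacetal (free 3-OH) | CCSC(SCC)C[C@H](O)[C@@H]1OC(C)(C)OC1 | intermediate
4 | 2-deoxy-4,5-O-isopropylidene-3-O-(4-methoxybenzyl)-D-erythro-pentose diethyl dithioacetal | CCSC(SCC)C[C@H](OCc1ccc(OC)cc1)[C@@H]1OC(C)(C)OC1 | intermediate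
5 | 2-deoxy-3-O-(4-methoxybenzyl)-D-erythro-pentose diethyl dithioacetal (4,5-diol) | CCSC(SCC)C[C@H](OCc1ccc(OC)cc1)[C@H](O)CO | intermediate
6 | 5-O-[tert-butyl(diphenyl)silyl]-2-deoxy-3-O-(4-methoxybenzyl)-D-erythro-pentose diethyl dithioacetal (free 4-OH) | CCSC(SCC)C[C@H](OCc1ccc(OC)cc1)[C@H](O)CO[Si](c1ccccc1)(c1ccccc1)C(C)(C)C | intermediate
7 | (3S)-1-{[tert-butyl(diphenyl)silyl]oxy}-5,5-bis(ethylsulfanyl)-3-[(4-methoxybenzyl)oxy]pentan-2-one (C8 ketone) | CCSC(SCC)C[C@H](OCc1ccc(OC)cc1)C(=O)CO[Si](c1ccccc1)(c1ccccc1)C(C)(C)C | intermediate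
8 | ethoxyacetylene (ethoxyethyne) | CCOC#C | starting material
9 | ethoxyethynylmagnesium bromide (not isolated) | CCOC#C[Mg]Br | intermediate
10 | (3R,4S)-3-({[tert-butyl(diphenyl)silyl]oxy}methyl)-1-ethoxy-6,6-bis(ethylsulfanyl)-4-[(4-methoxybenzyl)oxy]hex-1-yn-3-ol | CCOC#C[C@@](O)(CO[Si](c1ccccc1)(c1ccccc1)C(C)(C)C)[C@@H](OCc1ccc(OC)cc1)CC(SCC)SCC | intermediate
11 | (1E,3R,4S)-3-({[tert-butyl(diphenyl)silyl]oxy}methyl)-1-ethoxy-6,6-bis(ethylsulfanyl)-4-[(4-methoxybenzyl)oxy]hex-1-en-3-ol | CCO/C=C/[C@@](O)(CO[Si](c1ccccc1)(c1ccccc1)C(C)(C)C)[C@@H](OCc1ccc(OC)cc1)CC(SCC)SCC | intermediate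
12 | triethylsilyl ether of 11 at the tertiary O8, (1E,3R,4S) | CCO/C=C/[C@@](O[Si](CC)(CC)CC)(CO[Si](c1ccccc1)(c1ccccc1)C(C)(C)C)[C@@H](OCc1ccc(OC)cc1)CC(SCC)SCC | intermediate
13 | (3S,4R,5E)-4-({[tert-butyl(diphenyl)silyl]oxy}methyl)-6-ethoxy-3-[(4-methoxybenzyl)oxy]-4-[(triethylsilyl)oxy]hex-5-enal (C5 aldehyde) | CCO/C=C/[C@@](O[Si](CC)(CC)CC)(CO[Si](c1ccccc1)(c1ccccc1)C(C)(C)C)[C@@H](OCc1ccc(OC)cc1)CC=O | intermediate
14 | methyl 3,3-dimethoxypropanoate | COC(CC(=O)OC)OC | starting material
15 | methyl formylacetate (methyl 3-oxopropanoate) | COC(=O)CC=O | intermediate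
16 | methyl (2Z,5S,6R,7E)-6-({[tert-butyl(diphenyl)silyl]oxy}methyl)-8-ethoxy-2-formyl-5-[(4-methoxybenzyl)oxy]-6-[(triethylsilyl)oxy]octa-2,7-dienoate, formyl trans to the chain (not isolated) | CCO/C=C/[C@@](O[Si](CC)(CC)CC)(CO[Si](c1ccccc1)(c1ccccc1)C(C)(C)C)[C@@H](OCc1ccc(OC)cc1)C/C=C(/C=O)C(=O)OC | intermediate
17 | methyl ester cycloadduct: cis-fused 1,4a,5,6,7,7a-hexahydrocyclopenta[c]pyran-4-carboxylate with 1β-OEt, 5β-H, 9β-H, 7β-O-(4-methoxybenzyl), 8α-OSiEt3, 8β-CH2OSiPh2tBu | CCO[C@@H]1OC=C(C(=O)OC)[C@H]2C[C@H](OCc3ccc(OC)cc3)[C@](O[Si](CC)(CC)CC)(CO[Si](c3ccccc3)(c3ccccc3)C(C)(C)C)[C@@H]12 | intermediate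
18 | C11 allylic alcohol: as 17 with C11 = CH2OH | CCO[C@@H]1OC=C(CO)[C@H]2C[C@H](OCc3ccc(OC)cc3)[C@](O[Si](CC)(CC)CC)(CO[Si](c3ccccc3)(c3ccccc3)C(C)(C)C)[C@@H]12 | intermediate
19 | C11 aldehyde: as 17 with C11 = CHO | CCO[C@@H]1OC=C(C=O)[C@H]2C[C@H](OCc3ccc(OC)cc3)[C@](O[Si](CC)(CC)CC)(CO[Si](c3ccccc3)(c3ccccc3)C(C)(C)C)[C@@H]12 | intermediate
20 | lactol: 1β-OH, 8α-OH, 7β-O-(4-methoxybenzyl), 8β-CH2OSiPh2tBu, C11 = CHO | O[C@@H]1OC=C(C=O)[C@H]2C[C@H](OCc3ccc(OC)cc3)[C@](O)(CO[Si](c3ccccc3)(c3ccccc3)C(C)(C)C)[C@@H]12 | intermediate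
21 | 1β-O-isovaleryl lactol ester: as 20 with O1 acylated by 3-methylbutanoyl | CC(C)CC(=O)O[C@@H]1OC=C(C=O)[C@H]2C[C@H](OCc3ccc(OC)cc3)[C@](O)(CO[Si](c3ccccc3)(c3ccccc3)C(C)(C)C)[C@@H]12 | intermediate
22 | C7 alcohol: 1β-O-isovaleryl, 7β-OH, 8α-OH, 8β-CH2OSiPh2tBu, C11 = CHO | CC(C)CC(=O)O[C@@H]1OC=C(C=O)[C@H]2C[C@H](O)[C@](O)(CO[Si](c3ccccc3)(c3ccccc3)C(C)(C)C)[C@@H]12 | intermediate
23 | p-coumaric acid, (E)-3-(4-hydroxyphenyl)acrylic acid | OC(=O)/C=C/c1ccc(O)cc1 | starting material
24 | tert-butyldimethylsilyl (E)-3-[4-(tert-butyldimethylsilyloxy)phenyl]acrylate (not isolated) | CC(C)(C)[Si](C)(C)OC(=O)/C=C/c1ccc(O[Si](C)(C)C(C)(C)C)cc1 | intermediate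
25 | (E)-3-[4-(tert-butyldimethylsilyloxy)phenyl]acrylic acid | CC(C)(C)[Si](C)(C)Oc1ccc(/C=C/C(=O)O)cc1 | intermediate
26 | protected 11-oxo-luzonoid A: 1β-O-isovaleryl, 7β-O-[(E)-4-(tert-butyldimethylsilyloxy)cinnamoyl], 8α-OH, 8β-CH2OSiPh2tBu, C11 = CHO | CC(C)CC(=O)O[C@@H]1OC=C(C=O)[C@H]2C[C@H](OC(=O)/C=C/c3ccc(O[Si](C)(C)C(C)(C)C)cc3)[C@](O)(CO[Si](c3ccccc3)(c3ccccc3)C(C)(C)C)[C@@H]12 | intermediate
27 | 11-oxo-luzonoid A: the target with C11 = CHO | CC(C)CC(=O)O[C@@H]1OC=C(C=O)[C@H]2C[C@H](OC(=O)/C=C/c3ccc(O)cc3)[C@](O)(CO)[C@@H]12 | intermediate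
28 | luzonoid A, (1S,5S,7S,8R,9S) in iridoid numbering | CC(C)CC(=O)O[C@@H]1OC=C(CO)[C@H]2C[C@H](OC(=O)/C=C/c3ccc(O)cc3)[C@](O)(CO)[C@@H]12 | target

**Step count and risks**

Total: 21 steps. Longest linear sequence: 19 steps (steps 1–10, 12–17 and 19–21 from 2-deoxy-D-ribose); steps 11 and 18 are one-step side branches.

Steps most likely to fail:

1. Step 12. The unsymmetrical oxadiene may cyclise sluggishly or through the ester carbonyl of the alkene isomer that has the formyl group cis to the chain. Base-induced loss of 4-methoxybenzyl alcohol from the β-alkoxy aldehyde or its alkylidene could then overtake the cycloaddition. Fallback: setting out from 13, the condensation would be run with malondialdehyde (set free from its sodium enolate NaOCH=CHCHO with AcOH, piperidine cat., CH2Cl2) in place of 15. This gives the symmetrical and more electron-poor alkylidene malondialdehyde F1, which has no alkene-isomer problem and should undergo the same cycloaddition faster. Its product is the 4-formyl acetal 19, so the route is rejoined at 19 and steps 13 and 14 fall away.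

2. Step 10. Electrophilic attack on the enol ether, its hydrolysis, or loss of the tertiary silyl ether may compete with the slow alkylative cleavage of the dithioacetal. Fallback: setting out from 6, the dithioacetal would be removed before any enol ether exists (I2, NaHCO3, acetone/H2O), which gives the furanose lactol F2. Reduction with NaBH4 gives the 1,4-diol F3, and pivaloyl chloride/pyridine at low temperature esterifies its primary hydroxyl to give the pivalate F4. Dess–Martin oxidation then gives the keto pivalate F5, and chelation-controlled addition of 9 as in step 7 gives the propargylic alcohol F6. LiAlH4 carries out the trans-reduction and removes the pivalate in the same operation, giving the (E)-enol ether diol F7. Et3SiOTf/2,6-lutidine (excess) gives the bis(triethylsilyl) ether F8. HF·pyridine buffered with pyridine cleaves only the primary silyl ether to give the primary alcohol F9, and Parikh–Doering oxidation (SO3·pyridine, DMSO, iPr2NEt) returns the route at 13.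

3. Step 15. Hydrolysis of the deactivated acetal at the formyl stage may be incomplete, or the freshly formed lactol may ring-open under acid and then suffer retro-aldol cleavage of C8–C9 or epimerisation at C9. Fallback: setting out from 17, the acetal would be hydrolysed at the ester stage (1 M aq. HCl/THF), where 2-alkoxy-dihydropyran-5-carboxylates are known to give well-behaved lactols, to give the lactol ester F10. tBuMe2SiCl/imidazole caps O1 to give the silyl acetal F11. iBu2AlH reduces the ester to the allylic alcohol F12, and MnO2 oxidises it to the formyl silyl acetal F13. Buffered Bu4NF/AcOH at −20 °C then releases the anomeric hydroxyl selectively under non-acidic conditions, and the route is rejoined at 20, which is acylated at once as in step 16.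

Further compounds
F1 | step 12 | (4S,5R,6E)-alkylidene malondialdehyde from 13, 2-substituted propanedial with the chain of 13 (not isolated) | CCO/C=C/[C@@](O[Si](CC)(CC)CC)(CO[Si](c1ccccc1)(c1ccccc1)C(C)(C)C)[C@@H](OCc1ccc(OC)cc1)CC=C(C=O)C=O
F2 | step 10 | 5-O-[tert-butyl(diphenyl)silyl]-2-deoxy-3-O-(4-methoxybenzyl)-D-erythro-pentofuranose (anomeric mixture) | OC1C[C@H](OCc2ccc(OC)cc2)[C@@H](CO[Si](c2ccccc2)(c2ccccc2)C(C)(C)C)O1
F3 | step 10 | 5-O-[tert-butyl(diphenyl)silyl]-2-deoxy-3-O-(4-methoxybenzyl)-D-erythro-pentitol (1,4-diol) | OCC[C@H](OCc1ccc(OC)cc1)[C@H](O)CO[Si](c1ccccc1)(c1ccccc1)C(C)(C)C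
F4 | step 10 | 1-O-pivaloyl derivative of F3 (free 4-OH) | CC(C)(C)C(=O)OCC[C@H](OCc1ccc(OC)cc1)[C@H](O)CO[Si](c1ccccc1)(c1ccccc1)C(C)(C)C
F5 | step 10 | (3S)-5-{[tert-butyl(diphenyl)silyl]oxy}-3-[(4-methoxybenzyl)oxy]-4-oxopentyl pivalate | CC(C)(C)C(=O)OCC[C@H](OCc1ccc(OC)cc1)C(=O)CO[Si](c1ccccc1)(c1ccccc1)C(C)(C)C
F6 | step 10 | (3S,4R)-4-({[tert-butyl(diphenyl)silyl]oxy}methyl)-6-ethoxy-4-hydroxy-3-[(4-methoxybenzyl)oxy]hex-5-ynyl pivalate | CCOC#C[C@@](O)(CO[Si](c1ccccc1)(c1ccccc1)C(C)(C)C)[C@@H](OCc1ccc(OC)cc1)CCOC(=O)C(C)(C)C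
F7 | step 10 | (3S,4R,5E)-4-({[tert-butyl(diphenyl)silyl]oxy}methyl)-6-ethoxy-3-[(4-methoxybenzyl)oxy]hex-5-ene-1,4-diol | CCO/C=C/[C@@](O)(CO[Si](c1ccccc1)(c1ccccc1)C(C)(C)C)[C@@H](OCc1ccc(OC)cc1)CCO
F8 | step 10 | 1,4-bis(triethylsilyl) ether of F7 | CCO/C=C/[C@@](O[Si](CC)(CC)CC)(CO[Si](c1ccccc1)(c1ccccc1)C(C)(C)C)[C@@H](OCc1ccc(OC)cc1)CCO[Si](CC)(CC)CC
F9 | step 10 | (3S,4R,5E)-4-({[tert-butyl(diphenyl)silyl]oxy}methyl)-6-ethoxy-3-[(4-methoxybenzyl)oxy]-4-[(triethylsilyl)oxy]hex-5-en-1-ol | CCO/C=C/[C@@](O[Si](CC)(CC)CC)(CO[Si](c1ccccc1)(c1ccccc1)C(C)(C)C)[C@@H](OCc1ccc(OC)cc1)CCO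
F10 | step 15 | lactol ester: 1β-OH, 8α-OH, 7β-O-(4-methoxybenzyl), 8β-CH2OSiPh2tBu, C11 = CO2Me | O[C@@H]1OC=C(C(=O)OC)[C@H]2C[C@H](OCc3ccc(OC)cc3)[C@](O)(CO[Si](c3ccccc3)(c3ccccc3)C(C)(C)C)[C@@H]12
F11 | step 15 | 1β-O-tert-butyldimethylsilyl acetal of F10 | CC(C)(C)[Si](C)(C)O[C@@H]1OC=C(C(=O)OC)[C@H]2C[C@H](OCc3ccc(OC)cc3)[C@](O)(CO[Si](c3ccccc3)(c3ccccc3)C(C)(C)C)[C@@H]12
F12 | step 15 | C11 allylic alcohol of F11 (C11 = CH2OH) | CC(C)(C)[Si](C)(C)O[C@@H]1OC=C(CO)[C@H]2C[C@H](OCc3ccc(OC)cc3)[C@](O)(CO[Si](c3ccccc3)(c3ccccc3)C(C)(C)C)[C@@H]12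
F13 | step 15 | C11 aldehyde of F11 (C11 = CHO, 1β-OSiMe2tBu) | CC(C)(C)[Si](C)(C)O[C@@H]1OC=C(C=O)[C@H]2C[C@H](OCc3ccc(OC)cc3)[C@](O)(CO[Si](c3ccccc3)(c3ccccc3)C(C)(C)C)[C@@H]12
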